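**Retrosynthetic overview**

1. Target 41 is the head-to-tail [4+2] dimer of one triene monomer 40. The central cyclohexene (ring D) is formed last, from the terminal 2-alkyl-1,3-diene of one monomer and the terminal 1,1-disubstituted alkene of the other.
2. Monomer 40 comes from the α-alkylidene, cis-fused γ-lactone 34. This lactone (ring C) is a temporary ring: it fixes the cis hydroxyl/side-chain pair on the cyclopentane (ring B) and supplies the enolate for aldol condensation with dienal 30. Reduction opens it to the 1,4-diol.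
3. Lactone 25 comes from spiro β-hydroxy ketone 21 by α-alkylation trans to the carbinol carbon and hydroxyl-directed reduction.
4. Ketone 21 comes from enone–ketone 19 by a copper hydride reductive aldol that closes the cyclohexane (ring A) through the bond between the spiro carbon and the methyl carbinol carbon. Enabling feature: the carbinol carbon C(OH)CH3 of ring A and the oxygen-bearing carbon of ring B are both bonded to the spiro carbon. At the ketone level of ring B this is a β-hydroxy ketone whose α-carbon is the spiro carbon, with the methyl ketone 1,5 to it through ring A. The tetrasubstituted exocyclic alkene of ring A, next to the only pre-existing stereocentre, acts as the conformational lock.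
5. Enone 19 comes from auxiliary-controlled conjugate addition of a tetrasubstituted alkenyl Grignard reagent (alkynol carbomagnesiation) to an enoyl oxazolidinone, then cyclopentenone annulation and Tsuji–Wacker oxidation. Ring order: B, then A (key step), then C (temporary), then D.

Key step: step 12

Remark on the chemistry: the two stereocentres of ring D are formed far from the spiro units, so no control over them is assumed; step 24 plans a separation of cyclohexene diastereomers. TBS = tert-butyldimethylsilyl, TBDPS = tert-butyldiphenylsilyl.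

**Route**

Step 1
Reactants: 1 hex-1-en-5-yne
Product: 3 hept-6-en-2-yn-1-ol, via lithium acetylide 2 (not isolated)
Conditions: n-BuLi, THF, −78 °C; (CH2O)n, −78 °C → rt
Reagents that add atoms: formaldehyde (as paraformaldehyde), C=O
Why: Deprotonation of the terminal alkyne and 1,2-addition of the acetylide to formaldehyde should give the propargylic alcohol; no stereocentre is formed.

Step 2
Reactants: 3 hept-6-en-2-yn-1-ol
Product: 5 (Z)-3-iodo-2-methylhepta-2,6-dien-1-ol, via cyclic alkenylmagnesium alkoxide 4 (not isolated)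
Conditions: MeMgBr (3.5 equiv), CuI (10 mol%), THF, 0 °C → rt; I2, −78 → 0 °C
Reagents that add atoms: methylmagnesium bromide, C[Mg]Br; iodine, II
Why: Copper-catalysed, alkoxide-directed anti-carbomagnesiation of the propargylic alcohol places methyl on the alkyne carbon next to CH2OH and magnesium on the distal carbon in a five-membered chelate, and iodinolysis with retention should give the tetrasubstituted iodoalkene with iodine cis to CH2OH and methyl cis to the butenyl chain.

Step 3
Reactants: 5 (Z)-3-iodo-2-methylhepta-2,6-dien-1-ol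
Product: 6 (Z)-tert-butyl[(3-iodo-2-methylhepta-2,6-dien-1-yl)oxy]dimethylsilane
Conditions: TBSCl, imidazole, CH2Cl2, 0 °C → rt
Reagents that add atoms: tert-butyldimethylsilyl chloride, CC(C)(C)[Si](C)(C)Cl
Why: Standard silylation of the primary allylic alcohol protects it for the organometallic steps.

Step 4
Reactants: 7 pent-4-en-1-ol
Product: 8 tert-butyldimethyl(pent-4-en-1-yloxy)silane
Conditions: TBSCl, imidazole, CH2Cl2, rt
Reagents that add atoms: tert-butyldimethylsilyl chloride, CC(C)(C)[Si](C)(C)Cl
Why: Standard silylation of a primary alcohol.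

Step 5
Reactants: 9 (R)-4-benzyloxazolidin-2-one
Product: 10 (R)-3-acryloyl-4-benzyloxazolidin-2-one
Conditions: acryloyl chloride, Et3N, LiCl, THF, −20 → 0 °C
Reagents that add atoms: acryloyl chloride, C=CC(=O)Cl
Why: Lithium chloride-assisted N-acylation attaches the acryloyl unit to the oxazolidinone auxiliary.

Step 6
Reactants: 10 (R)-3-acryloyl-4-benzyloxazolidin-2-one, 8 tert-butyldimethyl(pent-4-en-1-yloxy)silane
Product: 11 (R)-4-benzyl-3-[(E)-6-(tert-butyldimethylsilyloxy)hex-2-enoyl]oxazolidin-2-one
Conditions: second-generation Hoveyda–Grubbs catalyst RuCl2(H2IMes)(=CH–C6H4-2-OiPr) (3 mol%), CH2Cl2, 40 °C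
Reagents that add atoms: none
Why: Olefin cross-metathesis of an electron-poor acryloyl imide with an unhindered terminal alkene is selective for the cross product and should give the E-enoyl imide.

Step 7
Reactants: 6 (Z)-tert-butyl[(3-iodo-2-methylhepta-2,6-dien-1-yl)oxy]dimethylsilane, 11 (R)-4-benzyl-3-[(E)-6-(tert-butyldimethylsilyloxy)hex-2-enoyl]oxazolidin-2-one
Product: 14 (R)-4-benzyl-3-[(S)-6-(TBS-oxy)-3-{(Z)-1-(TBS-oxy)-2-methylhepta-2,6-dien-3-yl}hexanoyl]oxazolidin-2-one, via alkenyllithium 12 (not isolated), via alkenylmagnesium bromide 13 (not isolated)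
Conditions: 6 (2 equiv), t-BuLi, Et2O, −78 °C; MgBr2·OEt2; CuBr·SMe2 (0.3 equiv), THF/Me2S, −40 °C; then 11, −40 → −10 °C
Reagents that add atoms: none
Why: Copper-promoted conjugate addition of the alkenyl Grignard reagent to the magnesium-chelated syn-s-cis N-enoyl oxazolidinone should occur on the alkene face opposite to the benzyl group and set the (S) stereocentre, while iodine–lithium exchange and transmetalation retain the alkene geometry.

Step 8
Reactants: 14 conjugate adduct
Product: 15 (S)-6-(TBS-oxy)-3-[(Z)-1-(TBS-oxy)-2-methylhepta-2,6-dien-3-yl]-N-methoxy-N-methylhexanamide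
Conditions: MeNH(OMe)·HCl, AlMe3, CH2Cl2, 0 °C → rt
Reagents that add atoms: N,O-dimethylhydroxylamine hydrochloride, CNOC.Cl
Why: Aluminium amide transamidation cleaves the exocyclic imide carbonyl, releases the auxiliary and gives the Weinreb amide; the β-stereocentre is not enolisable.

Step 9
Reactants: 15 Weinreb amide
Product: 16 (S)-9-(TBS-oxy)-6-[(Z)-1-(TBS-oxy)-2-methylhepta-2,6-dien-3-yl]-1,1-dimethoxynonan-4-one
Conditions: BrMg(CH2)2CH(OMe)2 (from 3-bromo-1,1-dimethoxypropane and Mg, THF), THF, 0 °C
Reagents that add atoms: (3,3-dimethoxypropyl)magnesium bromide, COC(CC[Mg]Br)OC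
Why: Weinreb ketone synthesis: the chelated tetrahedral intermediate should stop the Grignard addition at the ketone stage.

Step 10
Reactants: 16 keto acetal
Product: 18 2-[(5Z)-1,7-bis(TBS-oxy)-5-(but-3-en-1-yl)-6-methylhept-5-en-4-yl]cyclopent-2-en-1-one, via keto aldehyde 17 (not isolated)
Conditions: PPTS (0.2 equiv), acetone/H2O (10:1), rt; then KOH (0.1 M), MeOH, 0 °C → rt
Reagents that add atoms: none
Why: Mild acetal hydrolysis should spare the silyl ethers, and intramolecular aldol condensation of the 1,4-keto aldehyde (only the five-membered closure through the ketone α-methylene is possible) should give the 2-substituted cyclopent-2-enone; the adjacent stereocentre carries no acidifying group.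

Step 11
Reactants: 18 cyclopentenone with terminal alkene
Product: 19 2-[(5Z)-1,7-bis(TBS-oxy)-6-methyl-5-(3-oxobutyl)hept-5-en-4-yl]cyclopent-2-en-1-one
Conditions: PdCl2 (10 mol%), CuCl (1 equiv), O2 (1 atm), DMF/H2O (7:1), rt
Reagents that add atoms: water (oxygen of the new ketone; O2 is the terminal oxidant), O
Why: Tsuji–Wacker oxidation converts the monosubstituted terminal alkene into the methyl ketone and should leave the electron-poor enone and the hindered tetrasubstituted alkene untouched.

Step 12
Reactants: 19 enone–methyl ketone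
Product: 21 6-hydroxy-6-methyl-9-[(Z)-1-(TBS-oxy)propan-2-ylidene]-10-[3-(TBS-oxy)propyl]spiro[4.5]decan-1-one (hydroxyl, carbonyl carbon and silyloxypropyl chain mutually cis on ring A), via copper enolate 20 (not isolated)
Conditions: [(Ph3P)CuH]6 (0.25 equiv, 1.5 equiv hydride), toluene, −40 → 0 °C; aq. NH4Cl
Reagents that add atoms: none
Why: Monovalent copper hydride adds hydride to the unsubstituted β-carbon of the cyclopentenone and so generates, regiospecifically and without base, the tetrasubstituted copper enolate 20, whose α-carbon attacks the methyl ketone held five atoms away; the closest known reaction type is the copper hydride reductive aldol cyclisation of keto-enones. Ring A closes in the 6-(enolexo)-exo-trig mode onto the existing five-membered ring, which turns the enolate carbon into the spiro centre. The tertiary carbinol centre is set by the chelated, chair-like Zimmerman–Traxler arrangement (copper bridging enolate and ketone oxygens), which should place the new hydroxyl cis to the ring-B carbonyl carbon and the methyl group equatorial. The spiro centre is set by the neighbouring stereocentre: A(1,3) strain with the tetrasubstituted alkene (its CH2OTBS group is syn to that stereocentre) forces the silyloxypropyl chain axial in the chair, the bulkier vinylic ring carbon then stays away from the copper-bound enolate oxygen, and the chain should end cis to the carbonyl carbon. The step needs 1,4-reduction of the enone in preference to 1,2-reduction of either ketone, and aldol closure faster than protonation of the enolate; the unhindered enone β-position, the low temperature, the aprotic medium and the intramolecularity should secure this. Because the enolate is formed regiospecifically, the competing aldol of the methyl ketone enolate onto the ring ketone is excluded.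

Step 13
Reactants: 21 spiro β-hydroxy ketone
Product: 23 ethyl 2-[6-hydroxy-6-methyl-1-oxo-9-{(Z)-1-(TBS-oxy)propan-2-ylidene}-10-{3-(TBS-oxy)propyl}spiro[4.5]decan-2-yl]acetate (acetate arm trans to the carbinol carbon across ring B), via dilithium alkoxide enolate 22 (not isolated)
Conditions: LiN(iPr)2 (2.3 equiv), THF, −78 °C; ICH2CO2Et, DMPU, −78 → −45 °C; AcOH, −78 °C
Reagents that add atoms: ethyl iodoacetate, CCOC(=O)CI
Why: Enolisation is possible only at the ring-B methylene next to the ketone (the other α-carbon is the spiro centre), the enolate once formed cannot undergo retro-aldol cleavage, and the electrophile should approach trans to the fully substituted carbinol carbon on the spiro centre, which sets the new stereocentre.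

Step 14
Reactants: 23 keto ester
Product: 25 cis-fused γ-lactone on ring B (lactone oxygen on the former ketone carbon), via hydroxy ester 24 (not isolated)
Conditions: Me4NBH(OAc)3, MeCN/AcOH (1:1), −30 → 0 °C; then PPTS (cat.), toluene, 50 °C
Reagents that add atoms: none
Why: Hydroxyl-directed triacetoxyborohydride reduction delivers hydride intramolecularly from the tertiary alkoxyborohydride to the ketone face on which the carbinol carbon lies, which should give the anti 1,3-diol with the new hydroxyl cis to the acetate arm, and this pair then lactonises.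

Step 15
Reactants: 26 6-methylhept-5-en-2-one
Product: 28 6-methylhepta-1,5-dien-2-yl trifluoromethanesulfonate, via lithium enolate 27 (not isolated)
Conditions: LiN(iPr)2, THF, −78 °C; PhNTf2, −78 → 0 °C
Reagents that add atoms: N-phenylbis(trifluoromethanesulfonimide), O=S(=O)(N(c1ccccc1)S(=O)(=O)C(F)(F)F)C(F)(F)F
Why: Kinetic deprotonation at the methyl group and O-triflation should give the terminal enol triflate.

Step 16
Reactants: 28 enol triflate
Product: 30 (E)-8-methyl-4-methylidenenona-2,7-dienal, via diethyl acetal 29 (not isolated)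
Conditions: (E)-(EtO)2CHCH=CH–B(pin), Pd(PPh3)4 (5 mol%), K3PO4, dioxane/H2O, 60 °C; then 1 M HCl, THF, 0 °C
Reagents that add atoms: (E)-2-(3,3-diethoxyprop-1-en-1-yl)-4,4,5,5-tetramethyl-1,3,2-dioxaborolane, CCOC(OCC)/C=C/B1OC(C)(C)C(C)(C)O1; water, O
Why: Suzuki–Miyaura coupling of the alkenyl triflate with the E-alkenylboronate proceeds with retention, and acetal hydrolysis unmasks the E-dienal, which should be used cold and at once because it is prone to self-cycloaddition.

Step 17
Reactants: 25 tricyclic lactone, 30 dienal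
Product: 34 α-alkylidene lactone with the (E,E)-configured cross-conjugated triene side chain, via lactone enolate 31 (not isolated), via aldol adduct 32 (not isolated), via mesylate 33 (not isolated)
Conditions: LiN(iPr)2 (2.2 equiv), THF, −78 °C; 30; aq. work-up; crude: MsCl, Et3N, CH2Cl2, −20 °C; then DBU, 0 °C → rt
Reagents that add atoms: none
Why: Aldol addition of the lactone enolate to the enal carbonyl followed by mesylation of the secondary hydroxyl and E1cB elimination should give the thermodynamically preferred alkylidene lactone, with the dienyl chain cis to the ring-B carbon and trans to the carbonyl.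

Step 18
Reactants: 34 alkylidene lactone
Product: 35 diol (primary allylic alcohol on the side chain, secondary alcohol on ring B)
Conditions: iBu2AlH (6 equiv), CH2Cl2, −78 → 0 °C; aq. potassium sodium tartrate
Reagents that add atoms: none
Why: 1,2-Reduction of the conjugated lactone through the lactol/hydroxy enal should give the allylic primary alcohol and the ring-B secondary alcohol with all alkene geometries retained.

Step 19
Reactants: 35 diol
Product: 36 mono-TBDPS ether at the primary allylic oxygen
Conditions: TBDPSCl (1.1 equiv), imidazole, CH2Cl2, 0 °C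
Reagents that add atoms: tert-butyldiphenylsilyl chloride, CC(C)(C)[Si](Cl)(c1ccccc1)c1ccccc1
Why: The primary allylic hydroxyl should react far faster with the bulky chlorosilane than the secondary hydroxyl flanked by the spiro carbon or the tertiary hydroxyl.

Step 20
Reactants: 36 TBDPS ether carrying two TBS ethers
Product: 37 tetraol mono-TBDPS ether (free 3-hydroxypropyl and free tetrasubstituted allylic alcohol)
Conditions: HF·pyridine, pyridine, THF, 0 °C
Reagents that add atoms: none
Why: Buffered HF·pyridine should remove the two primary TBS ethers much faster than the primary TBDPS ether.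

Step 21
Reactants: 37 tetraol mono-TBDPS ether
Product: 38 (Z)-tetrasubstituted enal
Conditions: MnO2 (activated, excess), CH2Cl2, rt
Reagents that add atoms: none
Why: MnO2 oxidises only the free allylic primary alcohol (the other allylic oxygen is silylated, and saturated primary, secondary and tertiary alcohols are inert) and should give the enal without change of alkene geometry.

Step 22
Reactants: 38 enal
Product: 39 tetradecanoate of the 3-hydroxypropyl chain
Conditions: tetradecanoyl chloride (1.1 equiv), 2,4,6-collidine, CH2Cl2, −40 → 0 °C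
Reagents that add atoms: tetradecanoyl chloride, CCCCCCCCCCCCCC(=O)Cl
Why: Acylation should take place at the only unhindered (primary) hydroxyl in the presence of the hindered secondary and the tertiary hydroxyls.

Step 23
Reactants: 39 TBDPS-protected ester
Product: 40 monomer (triene diol with enal and tetradecanoate)
Conditions: Bu4NF, AcOH (1:1), THF, 0 °C → rt
Reagents that add atoms: none
Why: Acetic acid-buffered fluoride should cleave the silyl ether without touching the ester or the enal.

Step 24
Reactants: 40 monomer (two equivalents)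
Product: 41 CNP0458412.1
Conditions: 2 M in toluene, BHT (1 mol%), argon, dark, 110 °C, sealed tube; preparative HPLC
Reagents that add atoms: none
Why: Thermal Diels–Alder dimerisation of the kind known for myrcene-type trienes: the only diene that can become s-cis is the terminal 2-alkyl-1,3-diene (the inner diene is blocked by its Z-substituent), the terminal 1,1-disubstituted alkene of the second molecule is the most accessible, conjugation-activated dienophile, and the ortho/para preference joins the substituted diene terminus to the disubstituted dienophile carbon to form ring D with its quaternary centre; the two new stereocentres are not controlled by the remote spiro units, so 41 should form together with its cyclohexene diastereomers and has to be separated from them.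

**Compound list**

1 | hex-1-en-5-yne | C=CCCC#C | starting material
2 | lithium hex-5-en-1-yn-1-ide | [Li]C#CCCC=C | intermediate
3 | hept-6-en-2-yn-1-ol | OCC#CCCC=C | intermediate
4 | cyclic alkenylmagnesium alkoxide (3-(but-3-en-1-yl)-4-methyl-2,5-dihydro-1,2-oxamagnesole) | C=CCCC1=C(C)CO[Mg]1 | intermediate
5 | (Z)-3-iodo-2-methylhepta-2,6-dien-1-ol | OC/C(C)=C(\I)CCC=C | intermediate
6 | (Z)-tert-butyl[(3-iodo-2-methylhepta-2,6-dien-1-yl)oxy]dimethylsilane | CC(C)(C)[Si](C)(C)OC/C(C)=C(\I)CCC=C | intermediate
7 | pent-4-en-1-ol | OCCCC=C | starting material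
8 | tert-butyldimethyl(pent-4-en-1-yloxy)silane | C=CCCCO[Si](C)(C)C(C)(C)C | intermediate
9 | (R)-4-benzyloxazolidin-2-one | O=C1N[C@H](Cc2ccccc2)CO1 | starting material
10 | (R)-3-acryloyl-4-benzyloxazolidin-2-one | C=CC(=O)N1[C@H](Cc2ccccc2)COC1=O | intermediate
11 | (R)-4-benzyl-3-[(E)-6-(tert-butyldimethylsilyloxy)hex-2-enoyl]oxazolidin-2-one | O=C(/C=C/CCCO[Si](C)(C)C(C)(C)C)N1[C@H](Cc2ccccc2)COC1=O | intermediate
12 | (Z)-alkenyllithium from 6 (lithium cis to CH2OTBS) | CC(C)(C)[Si](C)(C)OC/C(C)=C(\[Li])CCC=C | intermediate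
13 | (Z)-alkenylmagnesium bromide from 12 | CC(C)(C)[Si](C)(C)OC/C(C)=C(\[Mg]Br)CCC=C | intermediate
14 | (R)-4-benzyl-3-[(S)-6-(TBS-oxy)-3-{(Z)-1-(TBS-oxy)-2-methylhepta-2,6-dien-3-yl}hexanoyl]oxazolidin-2-one | CC(C)(C)[Si](C)(C)OCCC[C@@H](CC(=O)N1[C@H](Cc2ccccc2)COC1=O)/C(=C(/C)CO[Si](C)(C)C(C)(C)C)CCC=C | intermediate
15 | (S)-6-(TBS-oxy)-3-[(Z)-1-(TBS-oxy)-2-methylhepta-2,6-dien-3-yl]-N-methoxy-N-methylhexanamide | CC(C)(C)[Si](C)(C)OCCC[C@@H](CC(=O)N(C)OC)/C(=C(/C)CO[Si](C)(C)C(C)(C)C)CCC=C | intermediate
16 | (S)-9-(TBS-oxy)-6-[(Z)-1-(TBS-oxy)-2-methylhepta-2,6-dien-3-yl]-1,1-dimethoxynonan-4-one | CC(C)(C)[Si](C)(C)OCCC[C@@H](CC(=O)CCC(OC)OC)/C(=C(/C)CO[Si](C)(C)C(C)(C)C)CCC=C | intermediate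
17 | (S)-9-(TBS-oxy)-6-[(Z)-1-(TBS-oxy)-2-methylhepta-2,6-dien-3-yl]-4-oxononanal | CC(C)(C)[Si](C)(C)OCCC[C@@H](CC(=O)CCC=O)/C(=C(/C)CO[Si](C)(C)C(C)(C)C)CCC=C | intermediate
18 | 2-[(5Z)-1,7-bis(TBS-oxy)-5-(but-3-en-1-yl)-6-methylhept-5-en-4-yl]cyclopent-2-en-1-one (chain CH configured as set in 14) | CC(C)(C)[Si](C)(C)OCCC[C@@H](C1=CCCC1=O)/C(=C(/C)CO[Si](C)(C)C(C)(C)C)CCC=C | intermediate
19 | 2-[(5Z)-1,7-bis(TBS-oxy)-6-methyl-5-(3-oxobutyl)hept-5-en-4-yl]cyclopent-2-en-1-one | CC(C)(C)[Si](C)(C)OCCC[C@@H](C1=CCCC1=O)/C(=C(/C)CO[Si](C)(C)C(C)(C)C)CCC(C)=O | intermediate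
20 | copper enolate of the 1,4-reduced cyclopentenone (phosphine ligands omitted) | CC(C)(C)[Si](C)(C)OCCC[C@@H](C1=C(O[Cu])CCC1)/C(=C(/C)CO[Si](C)(C)C(C)(C)C)CCC(C)=O | intermediate
21 | 6-hydroxy-6-methyl-9-[(Z)-1-(TBS-oxy)propan-2-ylidene]-10-[3-(TBS-oxy)propyl]spiro[4.5]decan-1-one; OH, carbonyl carbon and silyloxypropyl chain cis on ring A | CC(C)(C)[Si](C)(C)OCCC[C@@H]1/C(=C(/C)CO[Si](C)(C)C(C)(C)C)CC[C@](C)(O)[C@@]12CCCC2=O | intermediate
22 | dilithium alkoxide enolate of 21 | CC(C)(C)[Si](C)(C)OCCC[C@@H]1/C(=C(/C)CO[Si](C)(C)C(C)(C)C)CC[C@](C)(O[Li])[C@@]12CCC=C2O[Li] | intermediate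
23 | ethyl 2-(1-oxospiro[4.5]decan-2-yl)acetate derivative of 21; acetate arm trans to the carbinol carbon across ring B | CC(C)(C)[Si](C)(C)OCCC[C@@H]1/C(=C(/C)CO[Si](C)(C)C(C)(C)C)CC[C@](C)(O)[C@@]12CC[C@@H](CC(=O)OCC)C2=O | intermediate
24 | anti-1,3-diol hydroxy ester; ring-B hydroxyl cis to the acetate arm | CC(C)(C)[Si](C)(C)OCCC[C@@H]1/C(=C(/C)CO[Si](C)(C)C(C)(C)C)CC[C@](C)(O)[C@@]12CC[C@@H](CC(=O)OCC)[C@H]2O | intermediate
25 | tricyclic cis-fused γ-lactone (rings A, B and temporary ring C) | CC(C)(C)[Si](C)(C)OCCC[C@@H]1/C(=C(/C)CO[Si](C)(C)C(C)(C)C)CC[C@](C)(O)[C@@]12CC[C@H]3CC(=O)O[C@@H]23 | intermediate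
26 | 6-methylhept-5-en-2-one | CC(=O)CCC=C(C)C | starting material
27 | lithium 6-methylhepta-1,5-dien-2-olate | [Li]OC(=C)CCC=C(C)C | intermediate
28 | 6-methylhepta-1,5-dien-2-yl trifluoromethanesulfonate | C=C(OS(=O)(=O)C(F)(F)F)CCC=C(C)C | intermediate
29 | (E)-1,1-diethoxy-8-methyl-4-methylidenenona-2,7-diene | CCOC(OCC)/C=C/C(=C)CCC=C(C)C | intermediate
30 | (E)-8-methyl-4-methylidenenona-2,7-dienal | O=C/C=C/C(=C)CCC=C(C)C | intermediate
31 | dilithium lactone enolate of 25 | CC(C)(C)[Si](C)(C)OCCC[C@@H]1/C(=C(/C)CO[Si](C)(C)C(C)(C)C)CC[C@](C)(O[Li])[C@@]12CC[C@H]3C=C(O[Li])O[C@@H]23 | intermediate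
32 | aldol adduct (β-hydroxy lactone, mixture at the two new centres) | CC(C)(C)[Si](C)(C)OCCC[C@@H]1/C(=C(/C)CO[Si](C)(C)C(C)(C)C)CC[C@](C)(O)[C@@]12CC[C@H]3C(C(O)/C=C/C(=C)CCC=C(C)C)C(=O)O[C@@H]23 | intermediate
33 | secondary mesylate of 32 | CC(C)(C)[Si](C)(C)OCCC[C@@H]1/C(=C(/C)CO[Si](C)(C)C(C)(C)C)CC[C@](C)(O)[C@@]12CC[C@H]3C(C(OS(C)(=O)=O)/C=C/C(=C)CCC=C(C)C)C(=O)O[C@@H]23 | intermediate
34 | α-alkylidene lactone with (E,E)-triene side chain | CC(C)(C)[Si](C)(C)OCCC[C@@H]1/C(=C(/C)CO[Si](C)(C)C(C)(C)C)CC[C@](C)(O)[C@@]12CC[C@H]3/C(=C\C=C\C(=C)CCC=C(C)C)C(=O)O[C@@H]23 | intermediate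
35 | bis-TBS triene diol (primary allylic OH and ring-B secondary OH free) | CC(C)(C)[Si](C)(C)OCCC[C@@H]1/C(=C(/C)CO[Si](C)(C)C(C)(C)C)CC[C@](C)(O)[C@@]12CC[C@@H](/C(=C\C=C\C(=C)CCC=C(C)C)CO)[C@H]2O | intermediate
36 | primary allylic TBDPS ether of 35 | CC(C)(C)[Si](C)(C)OCCC[C@@H]1/C(=C(/C)CO[Si](C)(C)C(C)(C)C)CC[C@](C)(O)[C@@]12CC[C@@H](/C(=C\C=C\C(=C)CCC=C(C)C)CO[Si](c3ccccc3)(c3ccccc3)C(C)(C)C)[C@H]2O | intermediate
37 | tetraol mono-TBDPS ether (both TBS groups removed) | OCCC[C@@H]1/C(=C(/C)CO)CC[C@](C)(O)[C@@]12CC[C@@H](/C(=C\C=C\C(=C)CCC=C(C)C)CO[Si](c3ccccc3)(c3ccccc3)C(C)(C)C)[C@H]2O | intermediate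
38 | (Z)-tetrasubstituted enal, 3-hydroxypropyl chain free | OCCC[C@@H]1/C(=C(/C)C=O)CC[C@](C)(O)[C@@]12CC[C@@H](/C(=C\C=C\C(=C)CCC=C(C)C)CO[Si](c3ccccc3)(c3ccccc3)C(C)(C)C)[C@H]2O | intermediate
39 | tetradecanoate of 38 | CCCCCCCCCCCCCC(=O)OCCC[C@@H]1/C(=C(/C)C=O)CC[C@](C)(O)[C@@]12CC[C@@H](/C(=C\C=C\C(=C)CCC=C(C)C)CO[Si](c3ccccc3)(c3ccccc3)C(C)(C)C)[C@H]2O | intermediate
40 | monomer: spiro triene diol with enal and tetradecanoate | CCCCCCCCCCCCCC(=O)OCCC[C@@H]1/C(=C(/C)C=O)CC[C@](C)(O)[C@@]12CC[C@@H](/C(=C\C=C\C(=C)CCC=C(C)C)CO)[C@H]2O | intermediate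
41 | CNP0458412.1 | CCCCCCCCCCCCCC(=O)OCCC[C@@H]1/C(=C(/C)C=O)CC[C@](C)(O)[C@@]12CC[C@@H](/C(=C\C=C\[C@@]1(CCC=C(C)C)CCC(CCC=C(C)C)=C[C@@H]1/C=C(/CO)[C@@H]1CC[C@]3([C@H](CCCOC(=O)CCCCCCCCCCCCC)/C(=C(/C)C=O)CC[C@]3(C)O)[C@@H]1O)CO)[C@H]2O | target

**Step count and risks**

Total step count: 24. Longest linear sequence: 19 steps (steps 1–3, 7–14, 17–24).

The three steps most likely to fail:

Step 24 (dimerisation). What may go wrong: poor discrimination between the possible intermolecular cycloaddition modes (regiochemistry, endo/exo, facial sense) and loss of material by thermal oligomerisation. Fallback, a temporary silicon tether: it sets out from 40. Treatment of 40 with iPr2SiCl2 (0.5 equiv) and imidazole in concentrated CH2Cl2 at −20 °C should join the reactive primary allylic hydroxyls of two molecules as the bis(alkoxy)diisopropylsilane F1; the hindered secondary hydroxyl next to the spiro carbon is expected to react much more slowly. Heating F1 at high dilution (toluene, BHT, 110 °C) makes the cycloaddition intramolecular through a thirteen-membered tether ring, which allows only the head-to-tail pairing and cuts down the number of accessible transition states, and should give the tethered cycloadduct F2. HF·pyridine in THF/pyridine at 0 °C removes the silylene and the route comes back at 41.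

Step 12 (key step). What may go wrong: protonation of the copper enolate before ring closure (plain 1,4-reduction), or closure through the other chair with poor facial selectivity at the spiro carbon. Fallback, separation of enolate formation and ring closure: it sets out from 19. 1,4-Hydrosilylation with Et3SiH and RhCl(PPh3)3 (1 mol%) in THF at 40 °C should give the isolable, regiodefined triethylsilyl enol ether F3. A separate intramolecular Mukaiyama aldol reaction (TiCl4, CH2Cl2, −78 °C) then forms the same bond through a Lewis acid transition state in an aprotic medium, where protonation cannot compete and the facial preference can be tuned with the Lewis acid. Aqueous work-up comes back to the route at 21.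

Step 13 (alkylation next to the ring-B ketone). What may go wrong: poor facial selectivity of the attack on the enolate (the controlling centre is only 1,3-related) or retro-aldol opening of the tertiary alkoxide before enolisation is complete. Fallback, intramolecular delivery of the two-carbon arm from the ring-B oxygen: it sets out from 21. Dehydrogenation with IBX in DMSO at 65 °C should give the cyclopentenone F4, and hydroxyl-directed 1,2-reduction (Me4NBH(OAc)3, MeCN/AcOH, −30 °C) the allylic alcohol F5. NBS and ethyl vinyl ether (CH2Cl2, −40 °C) convert the secondary hydroxyl into the bromoacetal F6. Bu3SnH/AIBN in benzene at 80 °C triggers a 5-exo Ueno–Stork radical cyclisation, which can only give the cis-fused bicyclic ethyl acetal F7. PPTS in wet acetone gives the lactol F8, and Pr4NRuO4 with N-methylmorpholine N-oxide oxidises it to the lactone; the route is rejoined at 25.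

**Further compounds**

F1 | step 24 | bis(alkoxy)diisopropylsilane linking the primary allylic oxygens of two molecules of 40 | CCCCCCCCCCCCCC(=O)OCCC[C@@H]1/C(=C(/C)C=O)CC[C@](C)(O)[C@@]12CC[C@@H](/C(=C\C=C\C(=C)CCC=C(C)C)CO[Si](C(C)C)(C(C)C)OC/C(=C/C=C/C(=C)CCC=C(C)C)[C@@H]1CC[C@]3([C@H](CCCOC(=O)CCCCCCCCCCCCC)/C(=C(/C)C=O)CC[C@]3(C)O)[C@@H]1O)[C@H]2O
F2 | step 24 | tethered cycloadduct (41 with its two primary allylic oxygens bridged by diisopropylsilylene) | CCCCCCCCCCCCCC(=O)OCCC[C@@H]1/C(=C(/C)C=O)CC[C@](C)(O)[C@@]12CC[C@@H](/C(=C\C=C\[C@@]1(CCC=C(C)C)CCC(CCC=C(C)C)=C[C@@H]1/C=C(/CO[Si]4(C(C)C)C(C)C)[C@@H]1CC[C@]3([C@H](CCCOC(=O)CCCCCCCCCCCCC)/C(=C(/C)C=O)CC[C@]3(C)O)[C@@H]1O)CO4)[C@H]2O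
F3 | step 12 | triethylsilyl enol ether of the 1,4-reduced cyclopentenone | CC(C)(C)[Si](C)(C)OCCC[C@@H](C1=C(O[Si](CC)(CC)CC)CCC1)/C(=C(/C)CO[Si](C)(C)C(C)(C)C)CCC(C)=O
F4 | step 13 | spiro[4.5]dec-2-en-1-one (ring-B enone of 21) | CC(C)(C)[Si](C)(C)OCCC[C@@H]1/C(=C(/C)CO[Si](C)(C)C(C)(C)C)CC[C@](C)(O)[C@@]12CC=CC2=O
F5 | step 13 | ring-B allylic alcohol (anti to the tertiary hydroxyl) | CC(C)(C)[Si](C)(C)OCCC[C@@H]1/C(=C(/C)CO[Si](C)(C)C(C)(C)C)CC[C@](C)(O)[C@@]12CC=C[C@H]2O
F6 | step 13 | 2-bromo-1-ethoxyethyl acetal of F5 | CC(C)(C)[Si](C)(C)OCCC[C@@H]1/C(=C(/C)CO[Si](C)(C)C(C)(C)C)CC[C@](C)(O)[C@@]12CC=C[C@H]2OC(CBr)OCC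
F7 | step 13 | cis-fused bicyclic ethyl acetal (2-ethoxytetrahydrofuran on ring B) | CC(C)(C)[Si](C)(C)OCCC[C@@H]1/C(=C(/C)CO[Si](C)(C)C(C)(C)C)CC[C@](C)(O)[C@@]12CC[C@H]3CC(OCC)O[C@@H]23
F8 | step 13 | cis-fused lactol | CC(C)(C)[Si](C)(C)OCCC[C@@H]1/C(=C(/C)CO[Si](C)(C)C(C)(C)C)CC[C@](C)(O)[C@@]12CC[C@H]3CC(O)O[C@@H]23
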